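**Retrosynthetic overview**
- The strategy rests on the lactone ring O1–C2–C3–C4–C4a–C8a of the chroman-2-one. Taking O1 out joins C8a directly to C2 and leaves the five-membered ring C7a–C1(=O)–C2–C3–C3a of a 3-aryl-indan-1-one, which already carries the C4 stereocentre as indanone C3.
- Forward, O1 is inserted by Baeyer–Villiger ring expansion of the (3R)-3-aryl-4-bromo-6-silyloxyindan-1-one. The C5 bromide stands in for the styryl group, which is attached afterwards by Heck coupling with silylated 2-methoxy-4-vinylphenol, followed by removal of the three silyl groups.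
- The (R) centre comes from CBS reduction of the 3-arylindenone to the (1R)-indenol and a suprafacial 1,3-hydrogen shift that carries the chirality from C1 to C3.
- The indenone is made from 3′-bromo-5′-hydroxyacetophenone and vanillin: acid aldol condensation, Nazarov closure of the C3–C3a bond para to the ring-A hydroxyl, silylation, DDQ dehydrogenation.
- Ring order: the five-membered carbocycle is closed first (step 2) and then expanded to the six-membered lactone (step 7); both benzene rings are bought.

Key step: step 7

Assumption: the sense of induction in step 5 follows the usual CBS model (fused arene as the large group) and the hydrogen shift in step 6 is suprafacial; if the indanone proves to be (S), the (R)-catalyst is used in step 5. TBS = tert-butyldimethylsilyl.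

**Step 1**
Reactants: 1 3′-bromo-5′-hydroxyacetophenone; 2 vanillin
Product: 3 (E)-1-(3-bromo-5-hydroxyphenyl)-3-(4-hydroxy-3-methoxyphenyl)prop-2-en-1-one
Conditions: HCl (g), EtOH, 0 °C → rt
Reagents that add atoms: none
Why: Acid-catalysed Claisen–Schmidt (crossed aldol) condensation, in which the enol of 1 adds to the protonated aldehyde and the aldol dehydrates to the conjugated (E)-enone; acid is used because the free phenols, as phenoxides, would shut down the base-mediated variant.

**Step 2**
Reactants: 3 the chalcone
Product: 4 rac-4-bromo-6-hydroxy-3-(4-hydroxy-3-methoxyphenyl)indan-1-one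
Conditions: TFA (dilute), 80 °C, sealed tube
Reagents that add atoms: none
Why: Nazarov-type cyclisation of a chalcone, in which the O-protonated enone (a hydroxyallyl cation stabilised by the 4-hydroxy-3-methoxyphenyl group) should close onto ring-A carbon C2′, para to the hydroxyl and between the acyl-bearing carbon and C–Br, then rearomatise and ketonise; the new centre is racemic and is erased in step 4.

**Step 3**
Reactants: 4 the racemic indanone diphenol
Product: 5 rac-4-bromo-6-(TBSO)-3-[4-(TBSO)-3-methoxyphenyl]indan-1-one
Conditions: TBSCl, imidazole, DMF, rt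
Reagents that add atoms: tert-butyldimethylsilyl chloride, CC(C)(C)[Si](C)(C)Cl
Why: Standard silylation of both phenols, placed after the two acid steps because aryl silyl ethers would not survive a hydroxide-mediated condensation and are doubtful in hot TFA.

**Step 4**
Reactants: 5 the racemic bis-silyl indanone
Product: 6 4-bromo-6-(TBSO)-3-[4-(TBSO)-3-methoxyphenyl]-1H-inden-1-one
Conditions: DDQ, 1,4-dioxane, 100 °C
Reagents that add atoms: none
Why: DDQ dehydrogenation, in which hydride abstraction from the doubly benzylic C3–H (cation stabilised by the 4-silyloxyaryl group) and loss of a C2 proton should give the conjugated indenone and make C3 prochiral.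

**Step 5**
Reactants: 6 the indenone
Product: 7 (1R)-4-bromo-6-(TBSO)-3-[4-(TBSO)-3-methoxyphenyl]-1H-inden-1-ol
Conditions: (S)-Me-CBS (cat.), BH3·SMe2, THF, −20 °C; MeOH quench
Reagents that add atoms: none
Why: Corey–Bakshi–Shibata reduction, in which the oxazaborolidine–borane complex binds the carbonyl oxygen anti to the bulkier fused-arene flank (C7a) and delivers hydride 1,2 to one face of C1, which should set the (1R) carbinol centre.

**Step 6**
Reactants: 7 the (1R)-indenol
Product: 9 (3R)-4-bromo-6-(TBSO)-3-[4-(TBSO)-3-methoxyphenyl]indan-1-one, via enol tautomer 8 (not isolated)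
Conditions: DABCO (cat.), THF, 60 °C
Reagents that add atoms: none
Why: Base-mediated stereospecific 1,3-hydrogen shift of a 1H-inden-1-ol, in which DABCO removes the C1 hydrogen to give a tight indenide–ammonium ion pair and returns it to C3 on the same face, so that the (1R) centre of 7 should be transferred to the (3R) centre of 9 after ketonisation of enol 8.

**Step 7**
Reactants: 9 the (3R)-indanone
Product: 11 (4R)-5-bromo-7-(TBSO)-4-[4-(TBSO)-3-methoxyphenyl]chroman-2-one, via Criegee peroxy hemiketal 10 (not isolated)
Conditions: mCPBA, TsOH·H2O (cat.), CH2Cl2, 0 °C → rt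
Reagents that add atoms: 3-chloroperoxybenzoic acid, OOC(=O)c1cccc(Cl)c1
Why: Baeyer–Villiger oxidation, in which the acid-activated ketone C1 adds the peracid to give the peroxy hemiketal 10 and the aryl carbon C7a then shifts from C1 to the proximal peroxide oxygen as 3-chlorobenzoate leaves, so that oxygen enters between C7a and C1 (the C8a–O1 and O1–C2 bonds of the chromanone). The closest known reaction is the peracid ring expansion of 1-indanones, enantioenriched 3-aryl-1-indanones included, to 3,4-dihydrocoumarins. The six-membered lactone is not closed by a cyclisation but arises by one-atom expansion of the five-membered ketone ring. No stereocentre is formed, and C3 of 9 (C4 of 11) lies away from the migrating bond and should keep its (R) configuration. The selectivity needed is migration of sp2 C7a over the C2 methylene, which the higher migratory aptitude of aryl over primary alkyl should supply; Br and OSi are both meta to C7a and weaken it only inductively, so acid catalysis and low temperature are used and the crude product is checked for the isochroman-1-one isomer. Chemoselectivity rests on the substrate carrying a bromide in place of the peracid-sensitive stilbene and silyl ethers in place of free, oxidisable phenols.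

**Step 8**
Reactants: 12 2-methoxy-4-vinylphenol
Product: 13 tert-butyl(2-methoxy-4-vinylphenoxy)dimethylsilane
Conditions: TBSCl, imidazole, CH2Cl2, 0 °C → rt
Reagents that add atoms: tert-butyldimethylsilyl chloride, CC(C)(C)[Si](C)(C)Cl
Why: Standard phenol silylation, which keeps the coupling partner non-acidic and gives all three phenols of the final intermediate the same protecting group.

**Step 9**
Reactants: 11 the bromo lactone; 13 the silylated vinylphenol
Product: 14 (4R)-7-(TBSO)-4-[4-(TBSO)-3-methoxyphenyl]-5-[(E)-2-[4-(TBSO)-3-methoxyphenyl]ethenyl]chroman-2-one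
Conditions: Pd2(dba)3 (cat.), P(t-Bu)3·HBF4 (cat.), Cy2NMe, 1,4-dioxane, 80 °C
Reagents that add atoms: none
Why: Mizoroki–Heck reaction, in which the bulky electron-rich phosphine promotes oxidative addition at the hindered C5–Br and syn-insertion at the terminal alkene carbon followed by syn-β-hydride elimination should give the (E)-stilbene, while the amine base spares the aryl silyl ethers and the lactone.

**Step 10**
Reactants: 14 the tris-silyl stilbene lactone
Product: 15 (4R)-7-hydroxy-4-(4-hydroxy-3-methoxyphenyl)-5-[(E)-2-(4-hydroxy-3-methoxyphenyl)ethenyl]chroman-2-one (target)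
Conditions: TBAF, AcOH, THF, 0 °C
Reagents that add atoms: none
Why: Fluoride desilylation of the three aryl silyl ethers, buffered with acetic acid so that phenoxide or fluoride base does not open the aryl lactone; C4 is not an enolisable centre and should be unaffected.

**Compound list**
1 | 3′-bromo-5′-hydroxyacetophenone | CC(=O)c1cc(O)cc(Br)c1 | starting material
2 | vanillin | COc1cc(C=O)ccc1O | starting material
3 | (E)-1-(3-bromo-5-hydroxyphenyl)-3-(4-hydroxy-3-methoxyphenyl)prop-2-en-1-one | COc1cc(/C=C/C(=O)c2cc(O)cc(Br)c2)ccc1O | intermediate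
4 | rac-4-bromo-6-hydroxy-3-(4-hydroxy-3-methoxyphenyl)indan-1-one | COc1cc(C2CC(=O)c3cc(O)cc(Br)c32)ccc1O | intermediate
5 | rac-4-bromo-6-(TBSO)-3-[4-(TBSO)-3-methoxyphenyl]indan-1-one | COc1cc(C2CC(=O)c3cc(O[Si](C)(C)C(C)(C)C)cc(Br)c32)ccc1O[Si](C)(C)C(C)(C)C | intermediate
6 | 4-bromo-6-(TBSO)-3-[4-(TBSO)-3-methoxyphenyl]-1H-inden-1-one | COc1cc(C2=CC(=O)c3cc(O[Si](C)(C)C(C)(C)C)cc(Br)c32)ccc1O[Si](C)(C)C(C)(C)C | intermediate
7 | (1R)-4-bromo-6-(TBSO)-3-[4-(TBSO)-3-methoxyphenyl]-1H-inden-1-ol | O[C@@H]1C=C(c2ccc(O[Si](C)(C)C(C)(C)C)c(OC)c2)c2c(Br)cc(O[Si](C)(C)C(C)(C)C)cc21 | intermediate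
8 | enol tautomer of 9, (1R)-7-bromo-5-(TBSO)-1-[4-(TBSO)-3-methoxyphenyl]-1H-inden-3-ol | Brc1cc(O[Si](C)(C)C(C)(C)C)cc2c1[C@@H](c1ccc(O[Si](C)(C)C(C)(C)C)c(OC)c1)C=C2O | intermediate
9 | (3R)-4-bromo-6-(TBSO)-3-[4-(TBSO)-3-methoxyphenyl]indan-1-one | Brc1cc(O[Si](C)(C)C(C)(C)C)cc2c1[C@@H](c1ccc(O[Si](C)(C)C(C)(C)C)c(OC)c1)CC2=O | intermediate
10 | Criegee peroxy hemiketal of 9 with mCPBA (C1 epimers) | Brc1cc(O[Si](C)(C)C(C)(C)C)cc2c1[C@@H](c1ccc(O[Si](C)(C)C(C)(C)C)c(OC)c1)CC2(O)OOC(=O)c1cccc(Cl)c1 | intermediate
11 | (4R)-5-bromo-7-(TBSO)-4-[4-(TBSO)-3-methoxyphenyl]chroman-2-one | Brc1cc(O[Si](C)(C)C(C)(C)C)cc2c1[C@@H](c1ccc(O[Si](C)(C)C(C)(C)C)c(OC)c1)CC(=O)O2 | intermediate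
12 | 2-methoxy-4-vinylphenol | COc1cc(C=C)ccc1O | starting material
13 | tert-butyl(2-methoxy-4-vinylphenoxy)dimethylsilane | COc1cc(C=C)ccc1O[Si](C)(C)C(C)(C)C | intermediate
14 | (4R)-7-(TBSO)-4-[4-(TBSO)-3-methoxyphenyl]-5-[(E)-2-[4-(TBSO)-3-methoxyphenyl]ethenyl]chroman-2-one | COc1cc(/C=C/c2cc(O[Si](C)(C)C(C)(C)C)cc3c2[C@@H](c2ccc(O[Si](C)(C)C(C)(C)C)c(OC)c2)CC(=O)O3)ccc1O[Si](C)(C)C(C)(C)C | intermediate
15 | (4R)-7-hydroxy-4-(4-hydroxy-3-methoxyphenyl)-5-[(E)-2-(4-hydroxy-3-methoxyphenyl)ethenyl]chroman-2-one | COc1cc(/C=C/c2cc(O)cc3c2[C@@H](c2ccc(O)c(OC)c2)CC(=O)O3)ccc1O | target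

**Totals**
Total step count: 10. Longest linear sequence: 9 (steps 1–7, 9, 10).

**Steps most likely to fail**

1. Step 7 (key step). The C2 methylene may migrate in competition with the inductively deactivated C7a, giving the isochroman-1-one. Peracid addition to the aryl ketone may also be slow enough that the acid strips silyl groups first. Fallback, from 9 back to 11: the oxidation is steered by an α-halogen. Compound 9 is brominated at C2 with phenyltrimethylammonium tribromide (THF, 0 °C) to the trans ketone (2S,3R)-2,4-dibromo-6-(TBSO)-3-[4-(TBSO)-3-methoxyphenyl]indan-1-one F1; the configuration at C2 is of no consequence. mCPBA in CH2Cl2 should then insert oxygen on the aryl side only, because a bromine-bearing carbon is a very poor migrating group, giving (3S,4R)-3,5-dibromo-7-(TBSO)-4-[4-(TBSO)-3-methoxyphenyl]chroman-2-one F2. Zinc dust in AcOH/THF at 0 °C removes the α-bromine without touching the aryl bromide and returns the route to 11.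

2. Step 2. The cation may close at the other ortho carbon of ring A (between the hydroxyl and the acyl-bearing carbon), or alkylate the phenol rings of a second molecule instead of closing. Fallback, from 2 back to 5: the five-membered ring is closed at the C1–C7a bond instead, where the two-fold symmetry of a 3,5-dibromophenol unit removes the choice of site. Vanillin 2 is silylated (TBSCl, imidazole) to 4-(TBSO)-3-methoxybenzaldehyde F3. Commercial 3,5-dibromophenol is silylated to tert-butyl(3,5-dibromophenoxy)dimethylsilane F4, which LDA (THF, −78 °C) deprotonates between the two bromines. Addition to F3 gives [2,6-dibromo-4-(TBSO)phenyl][4-(TBSO)-3-methoxyphenyl]methanol F5. BF3·OEt2-mediated substitution of the benzhydrylic hydroxyl by 1-methoxy-1-(trimethylsilyloxy)ethene (CH2Cl2, −78 °C) gives methyl 3-[2,6-dibromo-4-(TBSO)phenyl]-3-[4-(TBSO)-3-methoxyphenyl]propanoate F6. Bromine–lithium exchange at one of the two equivalent bromines (n-BuLi, THF, −100 °C) and Parham cyclisation onto the ester should deliver 5, with the remaining bromine as the C4 bromide.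

3. Step 5. Enantioface discrimination in the 1,2-reduction may be poor, because both flanks of the carbonyl are planar sp2 carbons, and a low enantiomeric purity would be carried through step 6. Fallback, from 6 directly to 9 (7 and 8 are skipped): copper hydride-catalysed asymmetric conjugate reduction, which sets C3 by hydride delivery to the β-carbon instead of by chirality transfer. Conditions: Cu(OAc)2·H2O, a chiral bisphosphine such as p-Tol-BINAP or DTBM-SEGPHOS, polymethylhydrosiloxane, t-BuOH, toluene, 0 °C → rt. The ligand enantiomer that gives the (3R) product is chosen in a test run. No new compound is made.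

**Further compounds**
F1 | step 7 | (2S,3R)-2,4-dibromo-6-(TBSO)-3-[4-(TBSO)-3-methoxyphenyl]indan-1-one | Brc1cc(O[Si](C)(C)C(C)(C)C)cc2c1[C@@H](c1ccc(O[Si](C)(C)C(C)(C)C)c(OC)c1)[C@H](Br)C2=O
F2 | step 7 | (3S,4R)-3,5-dibromo-7-(TBSO)-4-[4-(TBSO)-3-methoxyphenyl]chroman-2-one | Brc1cc(O[Si](C)(C)C(C)(C)C)cc2c1[C@@H](c1ccc(O[Si](C)(C)C(C)(C)C)c(OC)c1)[C@H](Br)C(=O)O2
F3 | step 2 | 4-(TBSO)-3-methoxybenzaldehyde | COc1cc(C=O)ccc1O[Si](C)(C)C(C)(C)C
F4 | step 2 | tert-butyl(3,5-dibromophenoxy)dimethylsilane | CC(C)(C)[Si](C)(C)Oc1cc(Br)cc(Br)c1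
F5 | step 2 | rac-[2,6-dibromo-4-(TBSO)phenyl][4-(TBSO)-3-methoxyphenyl]methanol | COc1cc(C(O)c2c(Br)cc(O[Si](C)(C)C(C)(C)C)cc2Br)ccc1O[Si](C)(C)C(C)(C)C
F6 | step 2 | rac-methyl 3-[2,6-dibromo-4-(TBSO)phenyl]-3-[4-(TBSO)-3-methoxyphenyl]propanoate | COC(=O)CC(c1ccc(O[Si](C)(C)C(C)(C)C)c(OC)c1)c1c(Br)cc(O[Si](C)(C)C(C)(C)C)cc1Br
F0 | step 5 | none | none
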